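**Retrosynthetic overview**
1. Target ⇐ acetylation of the C3 hydroxyl and angeloylation of the side-chain carbinol ⇐ bicyclic hydroxy enal with the acrolein unit at C2 and a silyl ether at C3.
2. Key disconnection: the O1–C2 bond of the dihydrofuran ring together with the exocyclic =CH2. The bicyclic enal ⇐ acyclic o-hydroxyaryl γ-silyloxy enal (stored as its diethyl acetal) + formaldehyde.
3. Enabling feature: C2 is both the carbon bound to the phenolic O1 and the β-carbon of the C2–Cα–CHO unit, and Cα carries the =CH2. The O1–C2–Cα(=CH2)–CHO array is therefore what an oxa-Michael ring closure gives (enamine at Cα) when that same enamine is then methylenated; the C3 stereocentre next to C2 steers the closure.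
4. Acyclic phenol ⇐ O-allyl 5-acetylsalicylaldehyde + 3,3-diethoxypropyne. A catalytic asymmetric alkenylzinc addition sets C3, and asymmetric transfer hydrogenation of the acetyl group sets the side-chain carbinol.
5. Ring order: the benzene ring comes with the starting material. The dihydrofuran ring (O1, C2, C3, C3a, C7a) is the only ring made and is closed last, in the key step.

Key step: step 6

Assumption: 5-acetyl-2-hydroxybenzaldehyde is taken as a catalogue chemical (it is otherwise the Friedel–Crafts acetylation product of salicylaldehyde); locants follow 1-benzofuran numbering and Cα is the acrolein carbon bonded to C2.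

**Route**

Step 1
Reactants: 1 5-acetyl-2-hydroxybenzaldehyde
Product: 2 5-acetyl-2-(prop-2-en-1-yloxy)benzaldehyde
Conditions: allyl bromide, K2CO3, DMF, rt
Reagents that add atoms: allyl bromide C=CCBr
Why: Williamson etherification of the acidic phenol with a carbonate base should install an allyl ether that tolerates the organozinc, silylation and transfer-hydrogenation steps and is later removed under neutral palladium catalysis.

Step 2
Reactants: 2 5-acetyl-2-(prop-2-en-1-yloxy)benzaldehyde; 3 3,3-diethoxyprop-1-yne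
Product: 6 1-{3-[(1S,2E)-4,4-diethoxy-1-hydroxybut-2-en-1-yl]-4-(prop-2-en-1-yloxy)phenyl}ethan-1-one, via alkenylborane 4 (not isolated), via alkenylzinc 5 (not isolated)
Conditions: 3, Cy2BH, toluene, 0 °C to rt; Et2Zn, (−)-MIB [(2S)-3-exo-morpholinoisoborneol] (5 mol%), −78 °C; then 2, −20 to 0 °C; sat. aq. NH4Cl
Reagents that add atoms: 3,3-diethoxyprop-1-yne (compound 3) C#CC(OCC)OCC
Why: Alkyne hydroboration gives the (E)-alkenylborane, boron-to-zinc exchange gives the alkenylzinc, and the amino-alcohol-catalysed asymmetric alkenylzinc addition should deliver the alkenyl group to the Si face of the aldehyde under control of (−)-MIB, setting C3 as (S) while the much less electrophilic methyl ketone is left alone.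

Step 3
Reactants: 6 1-{3-[(1S,2E)-4,4-diethoxy-1-hydroxybut-2-en-1-yl]-4-(prop-2-en-1-yloxy)phenyl}ethan-1-one
Product: 7 1-{3-[(1S,2E)-1-{[tert-butyl(dimethyl)silyl]oxy}-4,4-diethoxybut-2-en-1-yl]-4-(prop-2-en-1-yloxy)phenyl}ethan-1-one
Conditions: TBSCl, imidazole, DMF, rt
Reagents that add atoms: tert-butyldimethylsilyl chloride CC(C)(C)[Si](C)(C)Cl
Why: Imidazole-promoted silylation of the secondary alcohol is non-acidic, so the allylic acetal survives, and it masks the C3 oxygen as a bulky, non-leaving silyl ether for the ring closure.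

Step 4
Reactants: 7 1-{3-[(1S,2E)-1-{[tert-butyl(dimethyl)silyl]oxy}-4,4-diethoxybut-2-en-1-yl]-4-(prop-2-en-1-yloxy)phenyl}ethan-1-one
Product: 8 (1R)-1-{3-[(1S,2E)-1-{[tert-butyl(dimethyl)silyl]oxy}-4,4-diethoxybut-2-en-1-yl]-4-(prop-2-en-1-yloxy)phenyl}ethan-1-ol
Conditions: RuCl[(R,R)-TsDPEN](p-cymene) (2 mol%), HCO2Na, H2O/MeOH (1:1), 40 °C
Reagents that add atoms: none
Why: Noyori asymmetric transfer hydrogenation with the (R,R)-ligand should reduce the aryl methyl ketone through the CH–π-organised outer-sphere transition state to the (R)-1-arylethanol, and the neutral aqueous formate medium spares acetal, silyl ether and alkenes.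

Step 5
Reactants: 8 (1R)-1-{3-[(1S,2E)-1-{[tert-butyl(dimethyl)silyl]oxy}-4,4-diethoxybut-2-en-1-yl]-4-(prop-2-en-1-yloxy)phenyl}ethan-1-ol
Product: 9 2-[(1S,2E)-1-{[tert-butyl(dimethyl)silyl]oxy}-4,4-diethoxybut-2-en-1-yl]-4-[(1R)-1-hydroxyethyl]phenol
Conditions: Pd(PPh3)4 (3 mol%), morpholine, THF, rt
Reagents that add atoms: none
Why: Tsuji–Trost deallylation: zerovalent palladium ionises only the aryl allyl ether (phenoxide leaving group) and morpholine traps the allyl fragment, so the phenol is released without touching the allylic silyl ether or the acetal.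

Step 6
Reactants: 9 2-[(1S,2E)-1-{[tert-butyl(dimethyl)silyl]oxy}-4,4-diethoxybut-2-en-1-yl]-4-[(1R)-1-hydroxyethyl]phenol
Product: 12 2-[(2S,3R)-3-{[tert-butyl(dimethyl)silyl]oxy}-5-[(1R)-1-hydroxyethyl]-2,3-dihydro-1-benzofuran-2-yl]prop-2-enal, via enal 10 (not isolated), via cyclised aldehyde 11 (not isolated)
Conditions: pyrrolidine (0.3 equiv), PhCO2H (1 equiv), iPrOH/H2O (5:1), rt; then 37% aq. CH2O (2 equiv), 45 °C
Reagents that add atoms: formaldehyde C=O; water O
Why: The benzoic acid buffer hydrolyses the allylic acetal to the (E)-enal, which condenses with pyrrolidine to a conjugated iminium ion; the phenolic O1 adds to its β-carbon C2 to form the O1–C2 bond, and the resulting enamine is then trapped by the iminium ion of formaldehyde (Mannich reaction) and loses pyrrolidine by β-elimination to unveil the exocyclic methylene. The closest known reaction types are the iminium-catalysed intramolecular oxa-Michael addition of phenols to enals and the secondary-amine-catalysed α-methylenation of aldehydes with aqueous formaldehyde, run here in sequence in one flask. The only ring closed is the dihydrofuran ring, in the 5-exo-trig mode by heteroatom conjugate addition. The new stereocentre C2 is controlled by the adjacent C3 stereocentre: the bulky silyloxy group sends the side chain to the opposite face, and because the oxa-Michael step is reversible under the conditions (retro-addition through the enamine, and amine conjugate addition to the product), cis material and both enal geometries should be funnelled to the more stable trans-(2S,3R) isomer. The step needs ring closure before methylenation and no γ-deprotonation of the iminium ion at C3; the first is secured because only the cyclised aldehyde has an enolisable α-position and formaldehyde is added after closure, the second by the fast attack of the ortho-phenol and the shielding of the C3–H by the silyl ether.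

Step 7
Reactants: 12 2-[(2S,3R)-3-{[tert-butyl(dimethyl)silyl]oxy}-5-[(1R)-1-hydroxyethyl]-2,3-dihydro-1-benzofuran-2-yl]prop-2-enal; 13 angelic acid [(2Z)-2-methylbut-2-enoic acid]
Product: 15 (1R)-1-[(2S,3R)-3-{[tert-butyl(dimethyl)silyl]oxy}-2-(3-oxoprop-1-en-2-yl)-2,3-dihydro-1-benzofuran-5-yl]ethyl (2Z)-2-methylbut-2-enoate, via mixed anhydride 14 (not isolated)
Conditions: 13, 2,4,6-Cl3C6H2COCl, Et3N, toluene, rt; then 12, 60 °C
Reagents that add atoms: angelic acid (compound 13) C/C=C(/C)C(O)=O
Why: Yamaguchi-type esterification through the preformed mixed anhydride, without a nucleophilic catalyst, should acylate the benzylic alcohol with retention at the carbinol carbon and without Z-to-E isomerisation of the angeloyl group, and it avoids amine conjugate addition to the 2-substituted acrolein.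

Step 8
Reactants: 15 (1R)-1-[(2S,3R)-3-{[tert-butyl(dimethyl)silyl]oxy}-2-(3-oxoprop-1-en-2-yl)-2,3-dihydro-1-benzofuran-5-yl]ethyl (2Z)-2-methylbut-2-enoate
Product: 16 (1R)-1-[(2S,3R)-3-hydroxy-2-(3-oxoprop-1-en-2-yl)-2,3-dihydro-1-benzofuran-5-yl]ethyl (2Z)-2-methylbut-2-enoate
Conditions: HF·pyridine, pyridine/THF, 0 °C to rt
Reagents that add atoms: none
Why: Buffered fluoride desilylation should free the C3 hydroxyl while the pyridine buffer keeps the benzylic ester, the benzylic C3 position and the enal intact; the trans arrangement prevents lactol formation with the aldehyde.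

Step 9
Reactants: 16 (1R)-1-[(2S,3R)-3-hydroxy-2-(3-oxoprop-1-en-2-yl)-2,3-dihydro-1-benzofuran-5-yl]ethyl (2Z)-2-methylbut-2-enoate
Product: 17 (1R)-1-[(2S,3R)-3-acetoxy-2-(3-oxoprop-1-en-2-yl)-2,3-dihydro-1-benzofuran-5-yl]ethyl (2Z)-2-methylbut-2-enoate (target)
Conditions: Ac2O, pyridine, CH2Cl2, 0 °C to rt
Reagents that add atoms: acetic anhydride CC(=O)OC(C)=O
Why: Pyridine-mediated O-acetylation of the secondary C3 alcohol proceeds with retention and, with no stronger nucleophilic catalyst present, should not disturb the acrolein unit or ionise C3.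

**Compound list**
1 | 5-acetyl-2-hydroxybenzaldehyde | CC(=O)c1ccc(O)c(C=O)c1 | starting material
2 | 5-acetyl-2-(prop-2-en-1-yloxy)benzaldehyde | CC(=O)c1ccc(OCC=C)c(C=O)c1 | intermediate
3 | 3,3-diethoxyprop-1-yne | C#CC(OCC)OCC | starting material
4 | dicyclohexyl[(E)-3,3-diethoxyprop-1-en-1-yl]borane | CCOC(OCC)/C=C/B(C1CCCCC1)C1CCCCC1 | intermediate (not isolated)
5 | [(E)-3,3-diethoxyprop-1-en-1-yl](ethyl)zinc | CC[Zn]/C=C/C(OCC)OCC | intermediate (not isolated)
6 | 1-{3-[(1S,2E)-4,4-diethoxy-1-hydroxybut-2-en-1-yl]-4-(prop-2-en-1-yloxy)phenyl}ethan-1-one | CC(=O)c1ccc(OCC=C)c(c1)[C@@H](O)/C=C/C(OCC)OCC | intermediate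
7 | 1-{3-[(1S,2E)-1-{[tert-butyl(dimethyl)silyl]oxy}-4,4-diethoxybut-2-en-1-yl]-4-(prop-2-en-1-yloxy)phenyl}ethan-1-one | CC(=O)c1ccc(OCC=C)c(c1)[C@@H](O[Si](C)(C)C(C)(C)C)/C=C/C(OCC)OCC | intermediate
8 | (1R)-1-{3-[(1S,2E)-1-{[tert-butyl(dimethyl)silyl]oxy}-4,4-diethoxybut-2-en-1-yl]-4-(prop-2-en-1-yloxy)phenyl}ethan-1-ol | C[C@@H](O)c1ccc(OCC=C)c(c1)[C@@H](O[Si](C)(C)C(C)(C)C)/C=C/C(OCC)OCC | intermediate
9 | 2-[(1S,2E)-1-{[tert-butyl(dimethyl)silyl]oxy}-4,4-diethoxybut-2-en-1-yl]-4-[(1R)-1-hydroxyethyl]phenol | C[C@@H](O)c1ccc(O)c(c1)[C@@H](O[Si](C)(C)C(C)(C)C)/C=C/C(OCC)OCC | intermediate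
10 | (2E,4S)-4-{[tert-butyl(dimethyl)silyl]oxy}-4-{2-hydroxy-5-[(1R)-1-hydroxyethyl]phenyl}but-2-enal | C[C@@H](O)c1ccc(O)c(c1)[C@@H](O[Si](C)(C)C(C)(C)C)/C=C/C=O | intermediate (not isolated)
11 | 2-[(2S,3R)-3-{[tert-butyl(dimethyl)silyl]oxy}-5-[(1R)-1-hydroxyethyl]-2,3-dihydro-1-benzofuran-2-yl]acetaldehyde | O=CC[C@@H]1Oc2ccc([C@@H](C)O)cc2[C@H]1O[Si](C)(C)C(C)(C)C | intermediate (not isolated)
12 | 2-[(2S,3R)-3-{[tert-butyl(dimethyl)silyl]oxy}-5-[(1R)-1-hydroxyethyl]-2,3-dihydro-1-benzofuran-2-yl]prop-2-enal | C=C(C=O)[C@@H]1Oc2ccc([C@@H](C)O)cc2[C@H]1O[Si](C)(C)C(C)(C)C | intermediate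
13 | angelic acid, (2Z)-2-methylbut-2-enoic acid | C/C=C(/C)C(O)=O | starting material
14 | (2Z)-2-methylbut-2-enoic 2,4,6-trichlorobenzoic anhydride | C/C=C(/C)C(=O)OC(=O)c1c(Cl)cc(Cl)cc1Cl | intermediate (not isolated)
15 | (1R)-1-[(2S,3R)-3-{[tert-butyl(dimethyl)silyl]oxy}-2-(3-oxoprop-1-en-2-yl)-2,3-dihydro-1-benzofuran-5-yl]ethyl (2Z)-2-methylbut-2-enoate | C=C(C=O)[C@@H]1Oc2ccc([C@@H](C)OC(=O)/C(C)=C\C)cc2[C@H]1O[Si](C)(C)C(C)(C)C | intermediate
16 | (1R)-1-[(2S,3R)-3-hydroxy-2-(3-oxoprop-1-en-2-yl)-2,3-dihydro-1-benzofuran-5-yl]ethyl (2Z)-2-methylbut-2-enoate | C=C(C=O)[C@@H]1Oc2ccc([C@@H](C)OC(=O)/C(C)=C\C)cc2[C@H]1O | intermediate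
17 | (1R)-1-[(2S,3R)-3-acetoxy-2-(3-oxoprop-1-en-2-yl)-2,3-dihydro-1-benzofuran-5-yl]ethyl (2Z)-2-methylbut-2-enoate | C=C(C=O)[C@@H]1Oc2ccc([C@@H](C)OC(=O)/C(C)=C\C)cc2[C@H]1OC(C)=O | target

**Count and risks**
Total step count: 9. Longest linear sequence: 9 steps (from 1).

Most likely to fail, step 6: γ-deprotonation of the iminium ion could scramble C3 or isomerise the chain to an enol silyl ether, the trans preference at C2 could be incomplete, or formaldehyde could aminomethylate the phenol before ring closure. The fallback separates the events and closes the ring without an amine. It sets out from 9: the acetal is hydrolysed with pyridinium p-toluenesulfonate in wet acetone to the enal 10, now isolated. The ring is then closed by phenoxide conjugate addition (catalytic Cs2CO3, MeCN, 0 °C, thermodynamic control) to the aldehyde 11, whose trans isomer is purified. Stoichiometric Eschenmoser methylenation (dimethylmethylideneammonium iodide, Et3N, CH2Cl2) gives the Mannich base 3-(dimethylamino)-2-(dihydrobenzofuran-2-yl)propanal F1, which should lose dimethylamine on warming with silica gel and so comes back to the route at 12.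

Second, step 2: coordination of the acetal oxygens to zinc could erode facial selectivity or favour ethyl transfer.

Third, step 7: the angeloyl group could isomerise from Z to E during activation, or the 2-substituted acrolein could be degraded by heat or nucleophiles during the acylation. The fallback changes the order so that the ester is made before the reactive methylene exists. It sets out from 9: the first stage of step 6 is run without formaldehyde and the aldehyde 11 is isolated. Esterification of 11 with the mixed anhydride 14 (toluene, rt to 60 °C) gives the angelate aldehyde F2. Amine-catalysed α-methylenation (pyrrolidine, propionic acid, 37% aq. CH2O, iPrOH, 45 °C) then comes back to the route at 15.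

Further compounds
F1 | step 6 | 3-(dimethylamino)-2-[(2S,3R)-3-{[tert-butyl(dimethyl)silyl]oxy}-5-[(1R)-1-hydroxyethyl]-2,3-dihydro-1-benzofuran-2-yl]propanal (both epimers at C2 of the propanal) | CN(C)CC(C=O)[C@@H]1Oc2ccc([C@@H](C)O)cc2[C@H]1O[Si](C)(C)C(C)(C)C
F2 | step 7 | (1R)-1-[(2S,3R)-3-{[tert-butyl(dimethyl)silyl]oxy}-2-(2-oxoethyl)-2,3-dihydro-1-benzofuran-5-yl]ethyl (2Z)-2-methylbut-2-enoate | O=CC[C@@H]1Oc2ccc([C@@H](C)OC(=O)/C(C)=C\C)cc2[C@H]1O[Si](C)(C)C(C)(C)C
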